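(Readings and results come from a simulation for an exercise, noise included.)

Count the partner. The meeting had three earlier runs before it, and one new flask to judge.

the same everywhere: free catalyst 0.18 mM

|  | substrate | partner | remark |
|---|---|---|---|
| summer | 0.10 M | 0.045 M | run made earlier |
| spring | 0.10 M | 0.18 M | run made earlier |
| autumn | 0.050 M | 0.090 M | run made earlier |
| flask | 0.10 M | 0.0900 M |  |

- summer (time / h: target / %): 0.333: 5.4; 1.00: 19.0; 1.50: 27.4; 2.50: 29.2; 4.00: 28.8; 5.00: 29.2; 6.00: 29.1
- spring (time / h: target / %): 0.333: 1.4; 1.00: 5.4; 1.50: 9.6; 2.50: 22.0; 4.00: 46.6; 5.00: 47.3; 6.00: 47.1
- autumn (time / h: target / %): 0.500: 8.6; 0.833: 15.9; 1.50: 36.7; 3.00: 76.8; 6.00: 77.9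

(scatter of a reading: 0.3 percentage points)

* apparent order in free catalyst when 30% of the substrate are converted (percent change of the rate of making target for one percent more free catalyst charged)
* factor on the rate of making target when 30% of the substrate are converted if partner is charged twice over

- no earlier run changes the charge of free catalyst; that part of a forecast is a guess

The first speaker began from the autumn run, which has the flask's starting [partner], and reckoned 56.7% as its lost share: the fraction of the partner charged that had not become target once the run went flat. The zero of this scale is the even case of one partner for each target. The summer run gave 35.3% and the spring run 73.8%, so the share climbed with the partner charged.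

The second speaker took the flat ends as the mark of a limiting reagent, with partner also leaving by a road that makes no target. The third objected that the autumn run has half the flask's substrate. The first replied that its opening rate of 8.60 mM h⁻¹ lay between the summer run's 16.2 mM h⁻¹ and the spring run's 4.20 mM h⁻¹, so substrate seemed to matter little. The meeting therefore expected the flask to stop near 39.0% target. As a guess, the first speaker put the catalyst order above 1, on the thought that more catalyst reaches 30% conversion sooner and leaves the loss less time.

The forecast, made apart and lower on that order, gave 1 and a partner factor of 0.9, reading the runs as having “a sudden stop rather than an equilibrium approach”.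

The flask gives an order of 1.2 and a factor of 0.920, and it ends with 40.0% target, 0% partner and 0.0500 M decomposed reagent.

    substrate + free catalyst → catalyst intermediate A (k = 370 L mol⁻¹ min⁻¹)
    partner + catalyst intermediate A → catalyst intermediate B (k = 400 L mol⁻¹ min⁻¹)
    catalyst intermediate B → catalyst intermediate C (k = 30.0 min⁻¹)
    catalyst intermediate C → free catalyst + target (k = 43.0 min⁻¹)
    partner + catalyst intermediate C ⇌ idle complex, settled at all times (K = 590 L mol⁻¹)
    partner → decomposed reagent (k = 0.00860 min⁻¹)

That decomposed reagent makes the flask's lost share 55.5%, beside the 56.7% carried from the autumn run. The path from partner to decomposed reagent accounts for part of the catalyst order: with that path taken away, the same flask has an order of 1.0 against 1.2. That path is also the largest single effect on the flask's apparent order in partner at 30% conversion, which without it is −1.2 against 0.14.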